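**Retrosynthetic overview**
1. Rings A and B form a cis-fused decalin with H5 and the C10 methyl on one face and quaternary C10 beside gem-dimethyl C4. They are cut at C4–C5 and C9–C10 back to a (6Z)-polyene β-keto ester (neryl bromide plus the methyl acetoacetate dianion); a chiral proton source closes both rings in one step.
2. The C8 ketone becomes the C8 methyl through its enol triflate and the ester carbon becomes C11. C11–C12 is made by alkylating the C11 allylic sulfone with an epoxide that carries C13 (Sharpless epoxidation), the C14≡C15 alkyne and C16.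
3. Ring C (spiro tetrahydrofuran): the C13 hydroxyl opens the 8β,9β-epoxide at C9 with inversion; dehydration then gives the C7=C8 olefin.
4. Ring B oxygens: C6 enone, 7β,8β-epoxide, acetolysis at C8 with inversion (8α-OAc, 7β-OH).
5. Ring D (2,3-dihydrofuran) is closed last by cycloisomerisation of the C16 alcohol onto the alkyne. Ring order: A and B together, then C, then D.

Key step: step 3

Remark (numbering): labdane numbering is used (C17 on C8, C18/C19 on C4, C20 on C10); β is the face of C20, and "5β" means H5 on that face (cis fusion).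
Assumption: (R)-BINOL monobenzyl ether (one O-benzylation of (R)-BINOL) is taken to give the 5R,10S series; if the sense proves opposite, the (S)-ligand is used in the same step.

Step 1
Reactants: 1 nerol
Product: 2 neryl bromide, (2Z)-1-bromo-3,7-dimethylocta-2,6-diene
Conditions: PBr3, pyridine (cat.), Et2O, −10 °C
Reagents that add atoms: phosphorus tribromide, BrP(Br)Br
Why: SN2-type conversion of the primary allylic alcohol into the bromide at low temperature should keep the Z geometry of the C2=C3 olefin.

Step 2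
Reactants: 3 methyl acetoacetate; 2 neryl bromide
Product: 5 methyl (6Z)-7,11-dimethyl-3-oxododeca-6,10-dienoate, via acetoacetate dianion 4 (not isolated)
Conditions: NaH, THF, 0 °C; n-BuLi, 0 °C; then 2, 0 °C → rt; H2O
Reagents that add atoms: none
Why: Weiler dianion alkylation: the more basic terminal carbanion of the dianion is alkylated by the primary allylic bromide (SN2), which leaves the Z olefin untouched.

Step 3
Reactants: 5 methyl (6Z)-7,11-dimethyl-3-oxododeca-6,10-dienoate
Product: 6 methyl (1R,4aR,8aS)-5,5,8a-trimethyl-2-oxodecahydronaphthalene-1-carboxylate (cis-fused: 5β-H and 10β-CH3; C8 ketone, C9 bearing the ester carbon C11)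
Conditions: (R)-BINOL monobenzyl ether·SnCl4 (2 equiv, pre-formed), 5 added as its 1:1 SnCl4 chelate, toluene, −78 °C; aq. NaHCO3
Reagents that add atoms: none
Why: Proposed new method: the SnCl4-activated phenolic O–H of the BINOL monoether protonates C3 of the terminal isopropylidene while C5 of the (Z)-C5=C10 olefin bonds to C4 (ring A, 6-endo-trig) and the tin-chelated enol carbon C9 captures C10 (ring B, 6-endo-trig), the C9 proton being returned at the end; the closest known reactions are the SnCl4-promoted bicyclisation of (E)-polyene β-keto esters and the BINOL ether–SnCl4 proton-initiated enantioselective cyclisation of aryl-terminated polyprenoids, neither of which has been run on a (Z)-polyene β-keto ester with a chiral acid. The chiral acid chooses between the two enantiomeric chair-like foldings of the chain as the C4–C5 bond forms, which fixes C5. Anti addition of C4 and C9 across the Z olefin then places H5 and the C10 methyl on the same face, so C10 is relayed from C5 by the olefin geometry (cis fusion). C9 is formed as the epimerisable β-keto ester centre and is flattened in step 4. The step needs enantioface control and a concerted second ring closure; the Z geometry and the strongly nucleophilic chelated enol are what secure the cis fusion, and 5 is added as its SnCl4 chelate so that the dicarbonyl does not strip tin from the chiral acid.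

Step 4
Reactants: 6 bicyclic β-keto ester
Product: 7 methyl (4aR,8aS)-5,5,8a-trimethyl-2-(trifluoromethylsulfonyloxy)-3,4,4a,5,6,7,8,8a-octahydronaphthalene-1-carboxylate
Conditions: Tf2O, i-Pr2NEt, CH2Cl2, −78 → 0 °C
Reagents that add atoms: triflic anhydride, O=S(=O)(OS(=O)(=O)C(F)(F)F)C(F)(F)F
Why: The β-keto ester enolises only between its two carbonyls, so O-sulfonylation gives the C8 enol triflate with a C8=C9 double bond (enol triflate formation).

Step 5
Reactants: 7 enol triflate
Product: 8 methyl (4aR,8aS)-2,5,5,8a-tetramethyl-3,4,4a,5,6,7,8,8a-octahydronaphthalene-1-carboxylate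
Conditions: MeMgBr, Fe(acac)3 (5 mol %), THF–NMP, −30 °C
Reagents that add atoms: methylmagnesium bromide, C[Mg]Br
Why: Iron-catalysed Kumada-type cross-coupling of the electron-poor enol triflate installs the C8 methyl (C17) faster than the Grignard reagent attacks the hindered ester.

Step 6
Reactants: 8 unsaturated ester
Product: 9 [(4aR,8aS)-2,5,5,8a-tetramethyl-3,4,4a,5,6,7,8,8a-octahydronaphthalen-1-yl]methanol
Conditions: i-Bu2AlH, CH2Cl2, −78 → 0 °C; aq. KNa tartrate
Reagents that add atoms: none
Why: 1,2-Reduction of the α,β-unsaturated ester by the aluminium hydride gives the allylic alcohol, so that C11 is now a CH2OH group.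

Step 7
Reactants: 9 allylic alcohol
Product: 11 (4aR,8aS)-2,5,5,8a-tetramethyl-1-[(phenylsulfonyl)methyl]-3,4,4a,5,6,7,8,8a-octahydronaphthalene, via allylic bromide 10 (not isolated)
Conditions: PBr3, pyridine (cat.), Et2O, −20 °C; then PhSO2Na, DMF, rt
Reagents that add atoms: sodium benzenesulfinate, [Na+].[O-]S(=O)c1ccccc1
Why: The primary allylic bromide is displaced in situ by the soft sulfur nucleophile (SN2 S-alkylation of a sulfinate), which gives the primary allylic sulfone with the tetrasubstituted C8=C9 olefin retained.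

Step 8
Reactants: 12 2-bromoprop-2-en-1-ol; 13 ethynyltrimethylsilane
Product: 14 2-methylidene-4-(trimethylsilyl)but-3-yn-1-ol
Conditions: PdCl2(PPh3)2 (2 mol %), CuI (4 mol %), Et3N, THF, rt
Reagents that add atoms: none
Why: Sonogashira coupling of the vinyl bromide with the terminal alkyne tolerates the free hydroxyl and gives the 2-alkynyl allylic alcohol.

Step 9
Reactants: 14 enynol
Product: 15 [(2S)-2-[(trimethylsilyl)ethynyl]oxiran-2-yl]methanol
Conditions: Ti(O-i-Pr)4 (cat.), L-(+)-diisopropyl tartrate (cat.), t-BuOOH, 4 Å molecular sieves, CH2Cl2, −20 °C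
Reagents that add atoms: tert-butyl hydroperoxide, CC(C)(C)OO
Why: Sharpless asymmetric epoxidation of a 2-substituted allylic alcohol: the L-(+)-tartrate complex delivers oxygen to the olefin face that gives the (S)-epoxide, which sets the future C13 by reagent control.

Step 10
Reactants: 15 epoxy alcohol
Product: 16 tert-butyl{[(2R)-2-[(trimethylsilyl)ethynyl]oxiran-2-yl]methoxy}diphenylsilane (same spatial arrangement as 15; the descriptor changes with the silyl ether)
Conditions: TBDPSCl, imidazole, CH2Cl2, 0 °C → rt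
Reagents that add atoms: tert-butyldiphenylsilyl chloride, CC(C)(C)[Si](Cl)(c1ccccc1)c1ccccc1
Why: Silylation of the primary alcohol under mild base leaves the epoxide untouched and gives an acid-stable ether for the later steps.

Step 11
Reactants: 11 allylic sulfone; 16 silyl-protected epoxide
Product: 18 (13S)-16-(tert-butyldiphenylsilyloxy)-11-(phenylsulfonyl)-15-(trimethylsilyl)-5β-labd-8-en-14-yn-13-ol (both C11 epimers), via lithiated sulfone 17 (not isolated)
Conditions: n-BuLi, THF–DMPU, −78 °C; then 16, −78 → 0 °C; H2O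
Reagents that add atoms: none
Why: Julia-type alkylation: the α-sulfonyl allyl carbanion attacks through C11 the CH2 terminus (C12) of the 2,2-disubstituted epoxide (SN2), which forms C11–C12 and frees the C13 tertiary alkoxide without touching the C13 stereocentre, the silyl cap on the alkyne disfavouring SN2′ attack.

Step 12
Reactants: 18 hydroxy sulfone
Product: 20 (13S)-16-(tert-butyldiphenylsilyloxy)-5β-labd-8-en-14-yn-13-ol, via desulfonylated silylalkyne 19 (not isolated)
Conditions: Na(Hg), Na2HPO4, MeOH–THF, −20 °C; then K2CO3, MeOH, rt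
Reagents that add atoms: none
Why: Reductive desulfonylation of the allylic sulfone with protonation of the allyl anion at the less substituted C11 terminus should restore the tetrasubstituted C8=C9 olefin, and methanolic carbonate then cleaves the alkynyl C–Si bond while the TBDPS ether survives.

Step 13
Reactants: 20 alkynyl tertiary alcohol
Product: 22 (13S)-16-(tert-butyldiphenylsilyloxy)-9α,13-epoxy-5β-labd-14-yn-8β-ol (8α-CH3), via 8β,9β-epoxide 21 (not isolated)
Conditions: mCPBA, NaHCO3, CH2Cl2, 0 °C; then camphorsulfonic acid (10 mol %), 0 °C → rt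
Reagents that add atoms: 3-chloroperbenzoic acid, O=C(OO)c1cccc(Cl)c1
Why: Peracid epoxidation of the electron-rich tetrasubstituted olefin (the alkyne is inert) should occur on the convex β face, because the pseudoaxial C10–C1 bond and ring A screen the α face, and acid-catalysed 5-exo-tet opening by the C13 hydroxyl at C9 with inversion then puts the C9–O bond on the α face and C11 on the β face (this sets C9), as in the related oxaspiro[4.5]decanol series.

Step 14
Reactants: 22 spiro hydroxy ether
Product: 23 (13S)-16-(tert-butyldiphenylsilyloxy)-9α,13-epoxy-5β-labd-7-en-14-yne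
Conditions: SOCl2, pyridine, CH2Cl2, −40 → 0 °C
Reagents that add atoms: none
Why: E2 dehydration through the chlorosulfite: C9 carries no hydrogen, so ring elimination can only run towards C7 and gives the trisubstituted C7=C8 olefin (Zaitsev); any exocyclic 8(17) isomer can be isomerised to this more stable ring olefin.

Step 15
Reactants: 23 C7=C8 olefin
Product: 24 (13S)-16-(tert-butyldiphenylsilyloxy)-9α,13-epoxy-5β-labd-7-en-14-yn-6-one
Conditions: CrO3, 3,5-dimethylpyrazole, CH2Cl2, −20 °C
Reagents that add atoms: chromium trioxide, O=[Cr](=O)=O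
Why: Chromium-based allylic oxidation converts the ring allylic methylene C6 into the enone carbonyl in preference to the C17 methyl; the alkyne, silyl ether and spiro ether are inert.

Step 16
Reactants: 24 enone
Product: 25 (13S)-16-(tert-butyldiphenylsilyloxy)-7β,8β:9α,13-diepoxy-5β-labd-14-yn-6-one
Conditions: dimethyldioxirane, acetone, 0 °C → rt
Reagents that add atoms: dimethyldioxirane, CC1(C)OO1
Why: Electrophilic epoxidation of the trisubstituted enone by the neutral dioxirane (no base, so the C5–H next to the ketone is not epimerised) should occur on the convex β face, anti to the axial C10–C1 bond that screens the α face of C8, which gives the 7β,8β-epoxide and thereby the β C7–O bond.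

Step 17
Reactants: 25 epoxy ketone
Product: 26 (13S)-8α-acetoxy-16-(tert-butyldiphenylsilyloxy)-9α,13-epoxy-7β-hydroxy-5β-labd-14-yn-6-one
Conditions: AcOH, Sc(OTf)3 (10 mol %), rt
Reagents that add atoms: acetic acid, CC(=O)O
Why: Acid-catalysed acetolysis of the α,β-epoxy ketone: the epoxide opens at the tertiary β-carbon C8 (C7 is deactivated by the adjacent carbonyl) and acetic acid enters anti to the departing oxygen (inversion at C8, trans-diaxial opening), which sets 8α-OAc with 8β-CH3 and leaves the 7β-hydroxyl.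

Step 18
Reactants: 26 silyl ether
Product: 27 (13S)-8α-acetoxy-9α,13-epoxy-7β,16-dihydroxy-5β-labd-14-yn-6-one
Conditions: HF·pyridine, pyridine, THF, 0 °C → rt
Reagents that add atoms: none
Why: Fluoride cleavage of the silyl ether under buffered, weakly acidic conditions should leave the β-acetoxy ketone and the α-ketol untouched.

Step 19
Reactants: 27 alkynol
Product: 28 CNP0275274.1, (5R,7R,8R,9S,10S,13S)-8α-acetoxy-9α,13:15,16-diepoxy-7β-hydroxy-5β-labd-14-en-6-one
Conditions: Mo(CO)6 (30 mol %), Et3N, Et2O, hν (350 nm); then 27, rt; chromatography on Et3N-deactivated silica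
Reagents that add atoms: none
Why: Alkynol cycloisomerisation through a molybdenum vinylidene: the C16 hydroxyl adds to the electrophilic terminal carbon C15 (5-endo) and proton transfer gives the 2,3-dihydrofuran under non-acidic conditions that suit the acid-labile enol ether; no stereocentre is touched.

**Compound list**
1 | nerol, (2Z)-3,7-dimethylocta-2,6-dien-1-ol | CC(C)=CCC/C(C)=C\CO | starting material
2 | neryl bromide | CC(C)=CCC/C(C)=C\CBr | intermediate
3 | methyl acetoacetate | COC(=O)CC(C)=O | starting material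
4 | sodium lithium dianion of methyl acetoacetate | [Na+].[Li+].[CH2-]C(=O)[CH-]C(=O)OC | intermediate (not isolated)
5 | methyl (6Z)-7,11-dimethyl-3-oxododeca-6,10-dienoate | COC(=O)CC(=O)CC/C=C(C)\CCC=C(C)C | intermediate
6 | methyl (1R,4aR,8aS)-5,5,8a-trimethyl-2-oxodecahydronaphthalene-1-carboxylate (cis-fused) | COC(=O)[C@H]1C(=O)CC[C@@H]2C(C)(C)CCC[C@]12C | intermediate
7 | C8 enol triflate of 6 | COC(=O)C1=C(OS(=O)(=O)C(F)(F)F)CC[C@@H]2C(C)(C)CCC[C@]12C | intermediate
8 | methyl (4aR,8aS)-2,5,5,8a-tetramethyl-3,4,4a,5,6,7,8,8a-octahydronaphthalene-1-carboxylate | COC(=O)C1=C(C)CC[C@@H]2C(C)(C)CCC[C@]12C | intermediate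
9 | corresponding C11 allylic alcohol | OCC1=C(C)CC[C@@H]2C(C)(C)CCC[C@]12C | intermediate
10 | corresponding C11 allylic bromide | BrCC1=C(C)CC[C@@H]2C(C)(C)CCC[C@]12C | intermediate (not isolated)
11 | corresponding C11 phenyl sulfone | O=S(=O)(CC1=C(C)CC[C@@H]2C(C)(C)CCC[C@]12C)c1ccccc1 | intermediate
12 | 2-bromoprop-2-en-1-ol | OCC(Br)=C | starting material
13 | ethynyltrimethylsilane | C#C[Si](C)(C)C | starting material
14 | 2-methylidene-4-(trimethylsilyl)but-3-yn-1-ol | OCC(=C)C#C[Si](C)(C)C | intermediate
15 | [(2S)-2-[(trimethylsilyl)ethynyl]oxiran-2-yl]methanol | OC[C@@]1(C#C[Si](C)(C)C)CO1 | intermediate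
16 | TBDPS ether of 15 | CC(C)(C)[Si](OC[C@@]1(C#C[Si](C)(C)C)CO1)(c1ccccc1)c1ccccc1 | intermediate
17 | C11-lithiated sulfone of 11 | [Li+].O=S(=O)([CH-]C1=C(C)CC[C@@H]2C(C)(C)CCC[C@]12C)c1ccccc1 | intermediate (not isolated)
18 | (13S)-16-(TBDPS-oxy)-11-(phenylsulfonyl)-15-(trimethylsilyl)-5β-labd-8-en-14-yn-13-ol, C11 epimers | O=S(=O)(C(C[C@](O)(C#C[Si](C)(C)C)CO[Si](c1ccccc1)(c1ccccc1)C(C)(C)C)C1=C(C)CC[C@@H]2C(C)(C)CCC[C@]12C)c1ccccc1 | intermediate
19 | (13S)-16-(TBDPS-oxy)-15-(trimethylsilyl)-5β-labd-8-en-14-yn-13-ol | C[Si](C)(C)C#C[C@@](O)(CCC1=C(C)CC[C@@H]2C(C)(C)CCC[C@]12C)CO[Si](c1ccccc1)(c1ccccc1)C(C)(C)C | intermediate (not isolated)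
20 | (13S)-16-(TBDPS-oxy)-5β-labd-8-en-14-yn-13-ol | C#C[C@@](O)(CCC1=C(C)CC[C@@H]2C(C)(C)CCC[C@]12C)CO[Si](c1ccccc1)(c1ccccc1)C(C)(C)C | intermediate
21 | 8β,9β-epoxide of 20 | C#C[C@@](O)(CC[C@]12O[C@@]1(C)CC[C@@H]3C(C)(C)CCC[C@]23C)CO[Si](c1ccccc1)(c1ccccc1)C(C)(C)C | intermediate (not isolated)
22 | (13S)-16-(TBDPS-oxy)-9α,13-epoxy-5β-labd-14-yn-8β-ol | C[C@]1(O)CC[C@@H]2C(C)(C)CCC[C@]2(C)[C@@]12CC[C@](C#C)(CO[Si](c3ccccc3)(c3ccccc3)C(C)(C)C)O2 | intermediate
23 | (13S)-16-(TBDPS-oxy)-9α,13-epoxy-5β-labd-7-en-14-yne | CC1=CC[C@@H]2C(C)(C)CCC[C@]2(C)[C@@]12CC[C@](C#C)(CO[Si](c3ccccc3)(c3ccccc3)C(C)(C)C)O2 | intermediate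
24 | (13S)-16-(TBDPS-oxy)-9α,13-epoxy-5β-labd-7-en-14-yn-6-one | CC1=CC(=O)[C@@H]2C(C)(C)CCC[C@]2(C)[C@@]12CC[C@](C#C)(CO[Si](c3ccccc3)(c3ccccc3)C(C)(C)C)O2 | intermediate
25 | (13S)-16-(TBDPS-oxy)-7β,8β:9α,13-diepoxy-5β-labd-14-yn-6-one | C[C@]12O[C@H]1C(=O)[C@@H]3C(C)(C)CCC[C@]3(C)[C@@]24CC[C@](C#C)(CO[Si](c5ccccc5)(c5ccccc5)C(C)(C)C)O4 | intermediate
26 | (13S)-8α-acetoxy-16-(TBDPS-oxy)-9α,13-epoxy-7β-hydroxy-5β-labd-14-yn-6-one | CC(=O)O[C@]1(C)[C@@H](O)C(=O)[C@@H]2C(C)(C)CCC[C@]2(C)[C@@]12CC[C@](C#C)(CO[Si](c3ccccc3)(c3ccccc3)C(C)(C)C)O2 | intermediate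
27 | (13S)-8α-acetoxy-9α,13-epoxy-7β,16-dihydroxy-5β-labd-14-yn-6-one | CC(=O)O[C@]1(C)[C@@H](O)C(=O)[C@@H]2C(C)(C)CCC[C@]2(C)[C@@]12CC[C@](C#C)(CO)O2 | intermediate
28 | CNP0275274.1, (5R,7R,8R,9S,10S,13S)-8α-acetoxy-9α,13:15,16-diepoxy-7β-hydroxy-5β-labd-14-en-6-one | CC(=O)O[C@]1(C)[C@@H](O)C(=O)[C@@H]2C(C)(C)CCC[C@]2(C)[C@@]12CC[C@@]1(C=COC1)O2 | target

**Step count**
Total: 19 steps. Longest linear sequence: 16 steps (steps 1–7 and 11–19); steps 8–10 make the side-chain epoxide.

**Steps most likely to fail**

Step 3 (key step). Three things may go wrong: the tin-bound dicarbonyl may pass on a proton achirally and erode the enantioselectivity; the cyclisation may run stepwise through a monocyclic cation, so that the Z geometry is no longer transmitted and the cis fusion is lost; and the enol oxygen instead of C9 may capture the C10 cation. The fallback uses known chemistry and sets out from 5. SnCl4 alone (CH2Cl2, 0 °C → rt), the established achiral promoter for β-keto ester terminated polyenes, would give the racemic cis-fused keto ester F1, freed from any trans-fused isomer by chromatography. Ester exchange with (1R,2S,5R)-menthol (DMAP cat., toluene, reflux, through the acylketene) would give two diastereomeric menthyl esters; the menthyl ester with the decalin of 6, F2, is separated by crystallisation or chromatography from the menthyl ester of the enantiomeric decalin F3. Methanolysis of F2 (MeOH, DMAP cat., toluene, sealed tube) comes back to the route at 6.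

Step 17. After ionisation at C8, a 1,2-acyl shift with ring contraction, loss of a C17 proton, or participation of the C9 ether oxygen may compete with capture by acetic acid, and the β-acetoxy ketone may lose acetic acid. The fallback sets out from 23 and installs the acetate before the ketone. Epoxidation of the C7=C8 olefin (mCPBA, NaHCO3, CH2Cl2) should give the 7β,8β-epoxide F4. Acetolysis of this simple trisubstituted epoxide (AcOH, NaOAc), with no carbonyl to migrate, opens it at tertiary C8 with inversion to the 7β-hydroxy-8α-acetate F5. Syn dehydration of the secondary C7 alcohol with the Burgess reagent can only run towards C6 and gives the Δ6 allylic acetate F6. Dihydroxylation (OsO4 cat., NMO) anti to the allylic acetate gives the 6β,7β-diol F7. Oxidation of the less hindered C6 hydroxyl with a sterically discriminating nitroxyl system (TEMPO cat., NaOCl, KBr, 0 °C) comes back to the route at 26.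

Step 13. The tetrasubstituted epoxide may rearrange under acid (alkyl or hydride shift), or 6-endo attack at C8 may compete with the 5-exo closure at C9. The fallback sets out from 20 and avoids a free epoxide and acid. Bromoetherification (NBS, CH2Cl2, −20 °C) should place the bromonium ion on the β face and let the C13 hydroxyl close at C9 anti to it, giving the 8β-bromo-9α,13-epoxide F8. Dehydrobromination (DBU, toluene, 80 °C), which can only run towards C7 within the ring, comes back to the route at 23.

Further compounds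
F1 | step 3 | racemic cis-fused methyl 5,5,8a-trimethyl-2-oxodecahydronaphthalene-1-carboxylate (both enantiomers) | COC(=O)C1C(=O)CC[C@@H]2C(C)(C)CCC[C@]12C.COC(=O)C1C(=O)CC[C@H]2C(C)(C)CCC[C@@]12C
F2 | step 3 | (1R,2S,5R)-menthyl ester with the decalin of 6 | CC(C)[C@@H]1CC[C@@H](C)C[C@H]1OC(=O)C1C(=O)CC[C@@H]2C(C)(C)CCC[C@]12C
F3 | step 3 | (1R,2S,5R)-menthyl ester of the enantiomeric decalin | CC(C)[C@@H]1CC[C@@H](C)C[C@H]1OC(=O)C1C(=O)CC[C@H]2C(C)(C)CCC[C@@]12C
F4 | step 17 | (13S)-16-(TBDPS-oxy)-7β,8β:9α,13-diepoxy-5β-labd-14-yne | C[C@]12O[C@H]1C[C@@H]3C(C)(C)CCC[C@]3(C)[C@@]24CC[C@](C#C)(CO[Si](c5ccccc5)(c5ccccc5)C(C)(C)C)O4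
F5 | step 17 | (13S)-8α-acetoxy-16-(TBDPS-oxy)-9α,13-epoxy-5β-labd-14-yn-7β-ol | CC(=O)O[C@]1(C)[C@@H](O)C[C@@H]2C(C)(C)CCC[C@]2(C)[C@@]12CC[C@](C#C)(CO[Si](c3ccccc3)(c3ccccc3)C(C)(C)C)O2
F6 | step 17 | (13S)-8α-acetoxy-16-(TBDPS-oxy)-9α,13-epoxy-5β-labd-6-en-14-yne | CC(=O)O[C@]1(C)C=C[C@@H]2C(C)(C)CCC[C@]2(C)[C@@]12CC[C@](C#C)(CO[Si](c3ccccc3)(c3ccccc3)C(C)(C)C)O2
F7 | step 17 | (13S)-8α-acetoxy-16-(TBDPS-oxy)-9α,13-epoxy-5β-labd-14-yne-6β,7β-diol | CC(=O)O[C@]1(C)[C@@H](O)[C@@H](O)[C@@H]2C(C)(C)CCC[C@]2(C)[C@@]12CC[C@](C#C)(CO[Si](c3ccccc3)(c3ccccc3)C(C)(C)C)O2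
F8 | step 13 | (13S)-8β-bromo-16-(TBDPS-oxy)-9α,13-epoxy-5β-labd-14-yne | C[C@]1(Br)CC[C@@H]2C(C)(C)CCC[C@]2(C)[C@@]12CC[C@](C#C)(CO[Si](c3ccccc3)(c3ccccc3)C(C)(C)C)O2
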